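**Plan**

1. The target is an achiral linear heptamer of seven aryl ether-linked rings, lettered A to G from the 2,4,6-trihydroxyphenoxy end. Rings E and C each carry five neighbouring oxygen-bearing carbons and one C–H.
2. Cuts, in retrosynthetic order: all 17 O–alkyl bonds (15 methyl, 2 ethyl); the aryl–O bonds at the doubly oxygen-flanked carbons of rings A, B, D and F (phenoxide plus 4-fluoro-3,5-dimethoxybenzaldehyde, the formyl group later turned into OH); and in rings E and C the C1–C2 bond.
3. Feature used: in ring E, C1 (oxygen to ring D), C6 (oxygen to ring F), C5 and C4 are the four carbons of squaric acid, and C3 (OH) with C2 (H) is a 1-ethoxyvinyl unit. The crowded E–O–F ether is therefore made as an aryl squarate, and ring E closes by forming C1–C2; ring C repeats this.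
4. Forward order: G and F (fluoride displacement, Dakin), ring E (squarate, ring expansion), ring D (displacement, Dakin), ring C (second ring expansion), ring B, ring A, then global dealkylation.
5. Stereochemistry: none in the target; the quaternary carbon of the cyclobutenones is racemic and is lost on aromatisation.

Key step: step 9

Remark: ring E (and ring C likewise) is numbered from the carbon bonded to the oxygen of ring D (ring B) as C1, through the C–H carbon as C2.
Remark: methyl and ethyl ethers are the only protecting groups, and the cyclobutenones 14 and 23 are used as racemates.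
Remark: 1-ethoxyvinyllithium 12 does not keep in THF, so step 7 is run afresh before each of its two uses (steps 8 and 13).

**Route**

Step 1
Reactants: 1 syringaldehyde (4-hydroxy-3,5-dimethoxybenzaldehyde)
Product: 2 4-fluoro-3,5-dimethoxybenzaldehyde
Conditions: PhenoFluor (1.2 equiv), CsF (3 equiv), toluene, 110 °C
Reagents that add atoms: PhenoFluor (2,2-difluoro-1,3-bis(2,6-diisopropylphenyl)-2,3-dihydro-1H-imidazole), FC1(F)N(c2c(C(C)C)cccc2C(C)C)C=CN1c1c(C(C)C)cccc1C(C)C; CsF, [Cs+].[F-] (its fluoride exchanges with that of the reagent)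
Why: Deoxyfluorination of a phenol: the phenol condenses with the difluoroimidazoline to a 2-aryloxyimidazolium bifluoride, and fluoride then replaces the urea leaving group at the ipso carbon in a concerted nucleophilic aromatic substitution that the para formyl group accelerates, while the aldehyde itself is not attacked by this reagent.

Step 2
Reactants: 3 3,4,5-trimethoxyphenol; 2 4-fluoro-3,5-dimethoxybenzaldehyde
Product: 4 3,5-dimethoxy-4-(3,4,5-trimethoxyphenoxy)benzaldehyde (F–G aldehyde)
Conditions: Cs2CO3, DMSO, 110 °C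
Reagents that add atoms: none
Why: Nucleophilic aromatic substitution by addition–elimination: the para formyl group stabilises the anionic adduct, fluoride is the preferred leaving group for this mechanism and the electron-rich phenoxide of 3 is unhindered.

Step 3
Reactants: 4 F–G aldehyde
Product: 6 3,5-dimethoxy-4-(3,4,5-trimethoxyphenoxy)phenol (F–G phenol), via aryl formate 5 (not isolated)
Conditions: mCPBA, CH2Cl2, 0 °C → rt; then K2CO3 (cat.), MeOH, rt
Reagents that add atoms: mCPBA (3-chloroperoxybenzoic acid), OOC(=O)c1cccc(Cl)c1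
Why: Dakin-type Baeyer–Villiger oxidation: in the peracid adduct of the aldehyde the electron-rich aryl group, which has an aryloxy donor para to the migrating carbon, migrates in preference to hydride, and the resulting formate is transesterified by methanol under mild base.

Step 4
Reactants: 7 squaric acid
Product: 8 squaryl dichloride (3,4-dichlorocyclobut-3-ene-1,2-dione)
Conditions: (COCl)2, DMF (cat.), CH2Cl2, 40 °C
Reagents that add atoms: oxalyl chloride, O=C(Cl)C(Cl)=O
Why: Acid chloride formation from a vinylogous carboxylic acid: the Vilsmeier-type chloroiminium salt from DMF and oxalyl chloride activates each enolic hydroxyl for replacement by chloride.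

Step 5
Reactants: 8 squaryl dichloride
Product: 9 3-chloro-4-methoxycyclobut-3-ene-1,2-dione
Conditions: MeOH (1.0 equiv), CH2Cl2, −20 °C → rt, N2 sweep
Reagents that add atoms: methanol, CO
Why: Addition–elimination at a vinylogous acid chloride: the methoxy group introduced first donates into the dione and makes the second chloride less reactive, so one equivalent of methanol at low temperature should stop at the ester chloride.

Step 6
Reactants: 6 F–G phenol; 9 3-chloro-4-methoxycyclobut-3-ene-1,2-dione
Product: 10 3-[3,5-dimethoxy-4-(3,4,5-trimethoxyphenoxy)phenoxy]-4-methoxycyclobut-3-ene-1,2-dione (aryl methyl squarate)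
Conditions: iPr2NEt, CH2Cl2, −40 → 0 °C
Reagents that add atoms: none
Why: Addition–elimination of the phenoxide at the chlorine-bearing carbon of the vinylogous acid chloride, where chloride leaves far more easily than methoxide, gives the mixed aryl methyl squarate, and O-attack of the phenoxide is favoured with this hard acylating agent under a hindered amine base.

Step 7
Reactants: 11 ethyl vinyl ether
Product: 12 1-ethoxyvinyllithium (obtained as a THF solution and used as such in steps 8 and 13)
Conditions: tBuLi (pentane), THF, −78 → 0 °C, then recooled to −78 °C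
Reagents that add atoms: tert-butyllithium, [Li]C(C)(C)C
Why: α-Lithiation of an enol ether: the vinylic hydrogen on the oxygen-bearing carbon is the most acidic one and the ether oxygen coordinates lithium, so tBuLi should metalate only that position.

Step 8
Reactants: 10 aryl methyl squarate; 12 1-ethoxyvinyllithium
Product: 14 racemic 2-[3,5-dimethoxy-4-(3,4,5-trimethoxyphenoxy)phenoxy]-4-(1-ethoxyvinyl)-3,4-dimethoxycyclobut-2-en-1-one, via lithium alkoxide 13 (not isolated)
Conditions: 12 (THF solution, 1.1 equiv) added to 10, THF, −78 °C; then MeOTf, −78 → 0 °C; filtration through Et3N-deactivated silica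
Reagents that add atoms: methyl trifluoromethanesulfonate, COS(=O)(=O)C(F)(F)F
Why: 1,2-Addition of an organolithium to a squarate ester with trapping of the alkoxide by O-methylation: the carbonyl next to the methoxy-bearing carbon is conjugated through the ring C=C with the weaker aryloxy donor and is also the less shielded one, so it should be attacked in preference, and the quaternary stereocentre so formed is racemic and is removed in step 9.

Step 9
Reactants: 14 racemic 2-aryloxy-4-(1-ethoxyvinyl)-3,4-dimethoxycyclobut-2-en-1-one (aryl = rings F–G)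
Product: 17 5-ethoxy-3,4-dimethoxy-2-[3,5-dimethoxy-4-(3,4,5-trimethoxyphenoxy)phenoxy]phenol (E–F–G phenol), via dienylketene 15 (not isolated), via cyclohexadienone 16 (not isolated)
Conditions: toluene (degassed), 110 °C, argon
Reagents that add atoms: none
Why: On heating, the cyclobutenone undergoes conrotatory 4π opening of the bond between the carbonyl carbon and the quaternary carbon, and the methoxy group on that carbon rotates outward, so that the (Z)-dienylketene 15 has the 1-ethoxyvinyl group on the same side as the ketene. Thermally allowed disrotatory 6π electrocyclisation, with the ketene C=C as one component of the triene, joins the ketene carbon to the vinyl CH2, forming the single new C–C bond and closing ring E as cyclohexa-2,4-dienone 16, which enolises to phenol 17. The closest known reaction type is the Moore ring expansion of squarate-derived 4-alkenyl-4-alkoxycyclobutenones to para-alkoxyphenols. No stereocentre is created, and the racemic quaternary centre of 14 is destroyed. The selectivity required is the direction of rotation in the ring opening, which the oxygen donor on the quaternary carbon secures by its strong preference for outward rotation; the position of the ring F oxygen next to the new hydroxyl is fixed by the constitution of 14. The four oxygen substituents lower the barrier of the opening so that refluxing toluene should suffice, and the aryl ethers have no competing thermal pathway.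

Step 10
Reactants: 17 E–F–G phenol; 2 4-fluoro-3,5-dimethoxybenzaldehyde
Product: 18 4-{5-ethoxy-3,4-dimethoxy-2-[3,5-dimethoxy-4-(3,4,5-trimethoxyphenoxy)phenoxy]phenoxy}-3,5-dimethoxybenzaldehyde (D–E–F–G aldehyde)
Conditions: Cs2CO3, DMSO, 120 °C, argon
Reagents that add atoms: none
Why: Nucleophilic aromatic substitution as in step 2: the small fluoride leaving group and the para formyl group should let the ortho-aryloxy phenoxide of 17 form the triply ortho-substituted diaryl ether, helped by the reactive phenoxide generated with Cs2CO3 and the higher temperature.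

Step 11
Reactants: 18 D–E–F–G aldehyde
Product: 20 4-{5-ethoxy-3,4-dimethoxy-2-[3,5-dimethoxy-4-(3,4,5-trimethoxyphenoxy)phenoxy]phenoxy}-3,5-dimethoxyphenol (D–E–F–G phenol), via aryl formate 19 (not isolated)
Conditions: mCPBA, CH2Cl2, 0 °C → rt; then K2CO3 (cat.), MeOH, rt
Reagents that add atoms: mCPBA (3-chloroperoxybenzoic acid), OOC(=O)c1cccc(Cl)c1
Why: Dakin-type Baeyer–Villiger oxidation as in step 3: the aldehyde is the only carbonyl group and should add the peracid faster than the alkoxylated rings are oxidised at 0 °C, the aryl group migrates and the formate is methanolysed.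

Step 12
Reactants: 20 D–E–F–G phenol; 9 3-chloro-4-methoxycyclobut-3-ene-1,2-dione
Product: 21 3-methoxy-4-(aryloxy)cyclobut-3-ene-1,2-dione in which aryloxy is the phenoxy residue of 20
Conditions: iPr2NEt, CH2Cl2, −40 → 0 °C
Reagents that add atoms: none
Why: Addition–elimination at the vinylogous acid chloride as in step 6, here with the phenoxide of 20, whose hydroxyl has two free ortho positions and is unhindered.

Step 13
Reactants: 21 aryl methyl squarate of 20; 12 1-ethoxyvinyllithium
Product: 23 racemic 2-(aryloxy)-4-(1-ethoxyvinyl)-3,4-dimethoxycyclobut-2-en-1-one in which aryloxy is the phenoxy residue of 20, via lithium alkoxide 22 (not isolated)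
Conditions: 12 (THF solution, 1.1 equiv) added to 21, THF, −78 °C; then MeOTf, −78 → 0 °C; filtration through Et3N-deactivated silica
Reagents that add atoms: methyl trifluoromethanesulfonate, COS(=O)(=O)C(F)(F)F
Why: Regioselective 1,2-addition of the organolithium and O-methylation as in step 8, with the same electronic and steric bias between the two carbonyl groups; the new quaternary stereocentre is racemic and is lost in step 14.

Step 14
Reactants: 23 racemic cyclobutenone with the D–E–F–G aryloxy group
Product: 26 5-ethoxy-3,4-dimethoxy-2-(aryloxy)phenol in which aryloxy is the phenoxy residue of 20 (C–D–E–F–G phenol), via dienylketene 24 (not isolated), via cyclohexadienone 25 (not isolated)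
Conditions: toluene (degassed), 110 °C, argon
Reagents that add atoms: none
Why: Moore ring expansion as in step 9: outward rotation of the methoxy group on the quaternary carbon in the 4π opening gives dienylketene 24 with the ethoxyvinyl group next to the ketene, 6π electrocyclisation closes ring C and enolisation gives the phenol with its free hydroxyl on the carbon that will carry the ring B oxygen.

Step 15
Reactants: 26 C–D–E–F–G phenol; 2 4-fluoro-3,5-dimethoxybenzaldehyde
Product: 27 3,5-dimethoxy-4-(aryloxy)benzaldehyde in which aryloxy is the phenoxy residue of 26 (hexamer aldehyde, formyl on ring B)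
Conditions: Cs2CO3, DMSO, 120 °C, argon
Reagents that add atoms: none
Why: Nucleophilic aromatic substitution as in step 10, with the same steric situation at the phenoxide (one ortho aryloxy group and one ortho hydrogen).

Step 16
Reactants: 27 hexamer aldehyde
Product: 29 3,5-dimethoxy-4-(aryloxy)phenol in which aryloxy is the phenoxy residue of 26 (hexamer phenol, hydroxyl on ring B), via aryl formate 28 (not isolated)
Conditions: mCPBA, CH2Cl2, 0 °C → rt; then K2CO3 (cat.), MeOH, rt
Reagents that add atoms: mCPBA (3-chloroperoxybenzoic acid), OOC(=O)c1cccc(Cl)c1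
Why: Dakin-type Baeyer–Villiger oxidation as in steps 3 and 11, with aryl migration from the electron-rich 4-aryloxy-3,5-dimethoxybenzaldehyde and methanolysis of the formate.

Step 17
Reactants: 29 hexamer phenol; 2 4-fluoro-3,5-dimethoxybenzaldehyde
Product: 30 3,5-dimethoxy-4-(aryloxy)benzaldehyde in which aryloxy is the phenoxy residue of 29 (heptamer aldehyde, formyl on ring A)
Conditions: Cs2CO3, DMSO, 110 °C, argon
Reagents that add atoms: none
Why: Nucleophilic aromatic substitution as in step 2, with a phenoxide that has two free ortho positions, so this ether formation should be the easiest of the four.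

Step 18
Reactants: 30 heptamer aldehyde
Product: 32 3,5-dimethoxy-4-(aryloxy)phenol in which aryloxy is the phenoxy residue of 29 (heptamer phenol with 15 methyl ethers, 2 ethyl ethers and one free hydroxyl on ring A), via aryl formate 31 (not isolated)
Conditions: mCPBA, CH2Cl2, 0 °C → rt; then K2CO3 (cat.), MeOH, rt
Reagents that add atoms: mCPBA (3-chloroperoxybenzoic acid), OOC(=O)c1cccc(Cl)c1
Why: Dakin-type Baeyer–Villiger oxidation as in steps 3, 11 and 16, which places the last oxygen para to the ether link and completes the 2,4,6-trioxygenated ring A.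

Step 19
Reactants: 32 heptamer phenol
Product: 33 CNP0292517.0 (target, 18 free hydroxyl groups)
Conditions: BBr3 (40 equiv), CH2Cl2, −78 °C → rt; then H2O, 0 °C; Sephadex LH-20, argon
Reagents that add atoms: none
Why: Lewis acid-mediated dealkylation of aryl alkyl ethers: BBr3 binds each ether oxygen and bromide removes the methyl or ethyl group by SN2 attack, whereas the diaryl ether bonds offer no sp3 carbon and survive, and aqueous quench hydrolyses the aryl borates.

**Compound list**

1 | syringaldehyde (4-hydroxy-3,5-dimethoxybenzaldehyde) | COc1cc(C=O)cc(OC)c1O | starting material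
2 | 4-fluoro-3,5-dimethoxybenzaldehyde | COc1cc(C=O)cc(OC)c1F | intermediate
3 | 3,4,5-trimethoxyphenol | COc1cc(O)cc(OC)c1OC | starting material
4 | 3,5-dimethoxy-4-(3,4,5-trimethoxyphenoxy)benzaldehyde (F–G aldehyde) | O=Cc1cc(OC)c(Oc2cc(OC)c(OC)c(OC)c2)c(OC)c1 | intermediate
5 | 3,5-dimethoxy-4-(3,4,5-trimethoxyphenoxy)phenyl formate | O=COc1cc(OC)c(Oc2cc(OC)c(OC)c(OC)c2)c(OC)c1 | intermediate
6 | 3,5-dimethoxy-4-(3,4,5-trimethoxyphenoxy)phenol (F–G phenol) | Oc1cc(OC)c(Oc2cc(OC)c(OC)c(OC)c2)c(OC)c1 | intermediate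
7 | squaric acid (3,4-dihydroxycyclobut-3-ene-1,2-dione) | OC1=C(O)C(=O)C1=O | starting material
8 | squaryl dichloride (3,4-dichlorocyclobut-3-ene-1,2-dione) | ClC1=C(Cl)C(=O)C1=O | intermediate
9 | 3-chloro-4-methoxycyclobut-3-ene-1,2-dione | COC1=C(Cl)C(=O)C1=O | intermediate
10 | 3-[3,5-dimethoxy-4-(3,4,5-trimethoxyphenoxy)phenoxy]-4-methoxycyclobut-3-ene-1,2-dione | COC1=C(Oc2cc(OC)c(Oc3cc(OC)c(OC)c(OC)c3)c(OC)c2)C(=O)C1=O | intermediate
11 | ethyl vinyl ether | C=COCC | starting material
12 | 1-ethoxyvinyllithium | [Li]C(=C)OCC | intermediate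
13 | racemic lithium 1-(1-ethoxyvinyl)-2-methoxy-4-oxo-3-[3,5-dimethoxy-4-(3,4,5-trimethoxyphenoxy)phenoxy]cyclobut-2-en-1-olate | C=C(OCC)C1([O-])C(OC)=C(Oc2cc(OC)c(Oc3cc(OC)c(OC)c(OC)c3)c(OC)c2)C1=O.[Li+] | intermediate
14 | racemic 2-[3,5-dimethoxy-4-(3,4,5-trimethoxyphenoxy)phenoxy]-4-(1-ethoxyvinyl)-3,4-dimethoxycyclobut-2-en-1-one | C=C(OCC)C1(OC)C(OC)=C(Oc2cc(OC)c(Oc3cc(OC)c(OC)c(OC)c3)c(OC)c2)C1=O | intermediate
15 | (3Z)-2-[3,5-dimethoxy-4-(3,4,5-trimethoxyphenoxy)phenoxy]-5-ethoxy-3,4-dimethoxyhexa-1,3,5-trien-1-one (dienylketene) | O=C=C(Oc1cc(OC)c(Oc2cc(OC)c(OC)c(OC)c2)c(OC)c1)/C(OC)=C(OC)\C(=C)OCC | intermediate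
16 | 2-[3,5-dimethoxy-4-(3,4,5-trimethoxyphenoxy)phenoxy]-5-ethoxy-3,4-dimethoxycyclohexa-2,4-dien-1-one | O=C1CC(OCC)=C(OC)C(OC)=C1Oc1cc(OC)c(Oc2cc(OC)c(OC)c(OC)c2)c(OC)c1 | intermediate
17 | 5-ethoxy-3,4-dimethoxy-2-[3,5-dimethoxy-4-(3,4,5-trimethoxyphenoxy)phenoxy]phenol (E–F–G phenol) | Oc1cc(OCC)c(OC)c(OC)c1Oc1cc(OC)c(Oc2cc(OC)c(OC)c(OC)c2)c(OC)c1 | intermediate
18 | 4-{5-ethoxy-3,4-dimethoxy-2-[3,5-dimethoxy-4-(3,4,5-trimethoxyphenoxy)phenoxy]phenoxy}-3,5-dimethoxybenzaldehyde (D–E–F–G aldehyde) | O=Cc1cc(OC)c(Oc2cc(OCC)c(OC)c(OC)c2Oc2cc(OC)c(Oc3cc(OC)c(OC)c(OC)c3)c(OC)c2)c(OC)c1 | intermediate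
19 | formate ester of phenol 20 | O=COc1cc(OC)c(Oc2cc(OCC)c(OC)c(OC)c2Oc2cc(OC)c(Oc3cc(OC)c(OC)c(OC)c3)c(OC)c2)c(OC)c1 | intermediate
20 | 4-{5-ethoxy-3,4-dimethoxy-2-[3,5-dimethoxy-4-(3,4,5-trimethoxyphenoxy)phenoxy]phenoxy}-3,5-dimethoxyphenol (D–E–F–G phenol) | Oc1cc(OC)c(Oc2cc(OCC)c(OC)c(OC)c2Oc2cc(OC)c(Oc3cc(OC)c(OC)c(OC)c3)c(OC)c2)c(OC)c1 | intermediate
21 | 3-methoxy-4-(aryloxy)cyclobut-3-ene-1,2-dione, aryloxy = phenoxy residue of 20 | COC1=C(Oc2cc(OC)c(Oc3cc(OCC)c(OC)c(OC)c3Oc3cc(OC)c(Oc4cc(OC)c(OC)c(OC)c4)c(OC)c3)c(OC)c2)C(=O)C1=O | intermediate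
22 | racemic lithium 1-(1-ethoxyvinyl)-2-methoxy-4-oxo-3-(aryloxy)cyclobut-2-en-1-olate, aryloxy = phenoxy residue of 20 | C=C(OCC)C1([O-])C(OC)=C(Oc2cc(OC)c(Oc3cc(OCC)c(OC)c(OC)c3Oc3cc(OC)c(Oc4cc(OC)c(OC)c(OC)c4)c(OC)c3)c(OC)c2)C1=O.[Li+] | intermediate
23 | racemic 2-(aryloxy)-4-(1-ethoxyvinyl)-3,4-dimethoxycyclobut-2-en-1-one, aryloxy = phenoxy residue of 20 | C=C(OCC)C1(OC)C(OC)=C(Oc2cc(OC)c(Oc3cc(OCC)c(OC)c(OC)c3Oc3cc(OC)c(Oc4cc(OC)c(OC)c(OC)c4)c(OC)c3)c(OC)c2)C1=O | intermediate
24 | (3Z)-2-(aryloxy)-5-ethoxy-3,4-dimethoxyhexa-1,3,5-trien-1-one, aryloxy = phenoxy residue of 20 (dienylketene) | O=C=C(Oc1cc(OC)c(Oc2cc(OCC)c(OC)c(OC)c2Oc2cc(OC)c(Oc3cc(OC)c(OC)c(OC)c3)c(OC)c2)c(OC)c1)/C(OC)=C(OC)\C(=C)OCC | intermediate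
25 | 2-(aryloxy)-5-ethoxy-3,4-dimethoxycyclohexa-2,4-dien-1-one, aryloxy = phenoxy residue of 20 | O=C1CC(OCC)=C(OC)C(OC)=C1Oc1cc(OC)c(Oc2cc(OCC)c(OC)c(OC)c2Oc2cc(OC)c(Oc3cc(OC)c(OC)c(OC)c3)c(OC)c2)c(OC)c1 | intermediate
26 | 5-ethoxy-3,4-dimethoxy-2-(aryloxy)phenol, aryloxy = phenoxy residue of 20 (C–D–E–F–G phenol) | Oc1cc(OCC)c(OC)c(OC)c1Oc1cc(OC)c(Oc2cc(OCC)c(OC)c(OC)c2Oc2cc(OC)c(Oc3cc(OC)c(OC)c(OC)c3)c(OC)c2)c(OC)c1 | intermediate
27 | 3,5-dimethoxy-4-(aryloxy)benzaldehyde, aryloxy = phenoxy residue of 26 (hexamer aldehyde) | O=Cc1cc(OC)c(Oc2cc(OCC)c(OC)c(OC)c2Oc2cc(OC)c(Oc3cc(OCC)c(OC)c(OC)c3Oc3cc(OC)c(Oc4cc(OC)c(OC)c(OC)c4)c(OC)c3)c(OC)c2)c(OC)c1 | intermediate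
28 | formate ester of phenol 29 | O=COc1cc(OC)c(Oc2cc(OCC)c(OC)c(OC)c2Oc2cc(OC)c(Oc3cc(OCC)c(OC)c(OC)c3Oc3cc(OC)c(Oc4cc(OC)c(OC)c(OC)c4)c(OC)c3)c(OC)c2)c(OC)c1 | intermediate
29 | 3,5-dimethoxy-4-(aryloxy)phenol, aryloxy = phenoxy residue of 26 (hexamer phenol) | Oc1cc(OC)c(Oc2cc(OCC)c(OC)c(OC)c2Oc2cc(OC)c(Oc3cc(OCC)c(OC)c(OC)c3Oc3cc(OC)c(Oc4cc(OC)c(OC)c(OC)c4)c(OC)c3)c(OC)c2)c(OC)c1 | intermediate
30 | 3,5-dimethoxy-4-(aryloxy)benzaldehyde, aryloxy = phenoxy residue of 29 (heptamer aldehyde) | O=Cc1cc(OC)c(Oc2cc(OC)c(Oc3cc(OCC)c(OC)c(OC)c3Oc3cc(OC)c(Oc4cc(OCC)c(OC)c(OC)c4Oc4cc(OC)c(Oc5cc(OC)c(OC)c(OC)c5)c(OC)c4)c(OC)c3)c(OC)c2)c(OC)c1 | intermediate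
31 | formate ester of phenol 32 | O=COc1cc(OC)c(Oc2cc(OC)c(Oc3cc(OCC)c(OC)c(OC)c3Oc3cc(OC)c(Oc4cc(OCC)c(OC)c(OC)c4Oc4cc(OC)c(Oc5cc(OC)c(OC)c(OC)c5)c(OC)c4)c(OC)c3)c(OC)c2)c(OC)c1 | intermediate
32 | 3,5-dimethoxy-4-(aryloxy)phenol, aryloxy = phenoxy residue of 29 (heptamer phenol, 15 OMe and 2 OEt) | Oc1cc(OC)c(Oc2cc(OC)c(Oc3cc(OCC)c(OC)c(OC)c3Oc3cc(OC)c(Oc4cc(OCC)c(OC)c(OC)c4Oc4cc(OC)c(Oc5cc(OC)c(OC)c(OC)c5)c(OC)c4)c(OC)c3)c(OC)c2)c(OC)c1 | intermediate
33 | CNP0292517.0 | Oc1cc(O)c(Oc2cc(O)c(Oc3cc(O)c(O)c(O)c3Oc3cc(O)c(Oc4cc(O)c(O)c(O)c4Oc4cc(O)c(Oc5cc(O)c(O)c(O)c5)c(O)c4)c(O)c3)c(O)c2)c(O)c1 | target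

**Count and risks**

Total steps: 19 (step 7 is carried out twice, once before step 8 and once before step 13). Longest linear sequence: 16 steps (1 → 2 → 4 → 6 → 10 → 14 → 17 → 18 → 20 → 21 → 23 → 26 → 27 → 29 → 30 → 32 → 33, that is steps 1, 2, 3, 6 and 8 to 19). Squaric acid enters through the two-step side branch 7 → 8 → 9 (steps 4 and 5), and ethyl vinyl ether through the one-step side branch 11 → 12 (step 7).

Steps most likely to fail:

1. Step 8 (and its repeat, step 13). The organolithium may attack the two carbonyl groups of the unsymmetrical squarate at similar rates, or displace the aryloxy group by conjugate addition–elimination; either would misplace the ring F oxygen after ring expansion. The fallback sets out from 6 and 8 and comes back at 14. Two equivalents of 6 are condensed with 8 (iPr2NEt, CH2Cl2, −40 °C) to the symmetrical bis(aryl) squarate F1, whose carbonyl groups are equivalent. Addition of 12 and trapping with MeOTf as in step 8 then give 2,3-bis(aryloxy)-4-(1-ethoxyvinyl)-4-methoxycyclobut-2-en-1-one F2. In F2 only the aryloxy group at C3 belongs to a vinylogous ester, so K2CO3 (cat.) in MeOH–THF at 0 °C should exchange it for methoxy by conjugate addition–elimination, releasing 6 for reuse and giving 14. The same detour serves for 23.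

2. Step 10 (and step 15). Displacement of a fluoride flanked by two methoxy groups by an ortho-aryloxy phenoxide may be too slow, so that the aldehyde and the electron-rich phenoxide degrade at the temperature needed. The fallback sets out from 17 and comes back at 18. It is a copper-catalysed Ullmann ether synthesis with commercial 4-bromo-3,5-dimethoxybenzaldehyde (CuI (copper monoiodide), picolinic acid, K3PO4, DMSO, 90–110 °C), in which the C–O bond forms at the metal and not through an anionic adduct (no compound outside the list is made, entry F0). The same coupling can also stand in for steps 2, 15 and 17, in which case step 1 is not needed.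

3. Step 19. Cleavage of 17 ether groups may stop short at the hindered positions of rings C and E, and the free polyphenol may oxidise during isolation. The fallback sets out from 32 and comes back at 33. After the BBr3 treatment and aqueous quench the crude product is acetylated at once (Ac2O, pyridine, rt) to the octadecaacetate F3, which is stable to air and chromatography and can be separated from under-dealkylated material (this is recycled through BBr3). Zemplén deacetylation of F3 (NaOMe (cat.), MeOH, argon, then acidic resin) then gives 33.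

**Further compounds**

F1 | step 8 | 3,4-bis[3,5-dimethoxy-4-(3,4,5-trimethoxyphenoxy)phenoxy]cyclobut-3-ene-1,2-dione | O=C1C(=O)C(Oc2cc(OC)c(Oc3cc(OC)c(OC)c(OC)c3)c(OC)c2)=C1Oc1cc(OC)c(Oc2cc(OC)c(OC)c(OC)c2)c(OC)c1
F2 | step 8 | racemic 2,3-bis[3,5-dimethoxy-4-(3,4,5-trimethoxyphenoxy)phenoxy]-4-(1-ethoxyvinyl)-4-methoxycyclobut-2-en-1-one | C=C(OCC)C1(OC)C(Oc2cc(OC)c(Oc3cc(OC)c(OC)c(OC)c3)c(OC)c2)=C(Oc2cc(OC)c(Oc3cc(OC)c(OC)c(OC)c3)c(OC)c2)C1=O
F0 | step 10 | none | none
F3 | step 19 | octadecaacetate of 33 | CC(=O)Oc1cc(OC(C)=O)c(Oc2cc(OC(C)=O)c(Oc3cc(OC(C)=O)c(OC(C)=O)c(OC(C)=O)c3Oc3cc(OC(C)=O)c(Oc4cc(OC(C)=O)c(OC(C)=O)c(OC(C)=O)c4Oc4cc(OC(C)=O)c(Oc5cc(OC(C)=O)c(OC(C)=O)c(OC(C)=O)c5)c(OC(C)=O)c4)c(OC(C)=O)c3)c(OC(C)=O)c2)c(OC(C)=O)c1
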